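What share of the Q ended as L in the flow tank delta, the fed flask gamma and the closed flask zeta, and in what order?

the same everywhere: Z 0.0500 mM; E 0.0750 M

|  | Q | remark | time |
|---|---|---|---|
| delta | 0.050 M | one stirred flow tank at steady state, fed with the mixture as stated, mean residence time 1.0 h |  |
| gamma | 0.050 M (fed, over 0.500 h) | all but Q at the start; Q goes in evenly over 0.500 h, the run ends at 1.0 h | 1.0 h |
| zeta | 0.050 M | a closed flask charged with all of it at once and left for 1.0 h | 1.0 h |

    Q + Z → D + Z + L (k1 = 26100 M⁻¹ h⁻¹)
    D ⇌ G + Z, settled at all times (K2 = 5.0 × 10⁻¹⁰ M)
    Q → D + L (k3 = 0.252 h⁻¹)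
    Q + D ⇌ Q.D, settled at all times (K4 = 3940 M⁻¹)
    D + E → D.E (k5 = 62.4 M⁻¹ h⁻¹)

1. order of the set-ups by the amount of L at the outlet or at the end, in percent of the Q put in, highest first (delta / gamma / zeta)
2. amount of L at the outlet or at the end, in percent of the Q put in, delta
3. amount of L at the outlet or at the end, in percent of the Q put in, gamma
4. amount of L at the outlet or at the end, in percent of the Q put in, zeta

I asked first where the charge must go and how fast. Step 1 gives Z back, and G per D is 1.00 × 10⁻⁵, so Z stayed as charged and free Q decayed pseudo-first-order with κ, k1 times Z plus k3, 1.56 h⁻¹.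

The charge divides into free Q, Q.D and L. Each L brought one D and each Q.D holds one D, so Q.D could not exceed L. That gave a bracket for zeta. Without binding, plain decay gave zeta a ceiling of 78.9%. With every D holding one Q, L in zeta climbs towards 0.5 of the charge with rate constant 3.11 h⁻¹. This lock-up floor, the L reached when each D made holds one Q, was 47.8%.

Binding leaks, though. For zeta I overcounted free D and D.E by reckoning them along the floor, which gave 12.5% of the charge. Crediting L with 0.5 of that leak brought the ceiling down to 54.0%.

The same balance gave floors of 37.8% for delta and 44.7% for gamma. I therefore committed to zeta above gamma above delta.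

The forecast gave 39.4%, 45.4% and 49.6% in the order zeta > gamma > delta, holding that “the yield is strongly product-inhibited”. Its zeta stood inside my bracket.

The simulation gave 39.3% for delta, 45.6% for gamma and 49.8% for zeta, in the order zeta > gamma > delta. In zeta at 1.00 h, Q.D held 42.2% of the charge beside 7.93% of free Q. Zeta stood 2.0 percentage points above the floor and 29 points below plain decay, closer to the lock-up line than to plain decay.

For zeta read at 15 min, the floor gives 27.0% and plain decay 32.2%. That reading gave 27.1%, with Q.D at 26.7%.

Its constants were set for the occasion; the flask was simulated.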